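## The problem

Siphulin (15) is an achiral 2-benzylchromone. Ring A is a resorcinol-type benzo ring with a heptyl chain at C5 and a phenol at C7. Ring B is the 4-pyranone. Ring C is a 2-carboxy-3,5-dihydroxyphenyl unit joined to C2 through a single methylene carbon. With no stereocentre, the task is one of connectivity, regiochemistry and functional-group tolerance.

- **Regiochemistry on ring A.** The heptyl group must sit peri to the C4 carbonyl, on the more crowded side of ring A, so the step that fixes the ring A pattern must be unambiguous.
- **Ring C acid.** It is a beta-resorcylic acid that decarboxylates readily in acid or on heating. Its ester is flanked by two ortho substituents and is hydrolysed only by forcing hydroxide, which would open the pyranone.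
- **The C2 methylene.** In any open-chain 1,3-diketone precursor it lies between a ketone and an aryl ring with an ortho ester, so base invites isocoumarin or naphthol formation.
- **The C2-C3 double bond.** It is reducible and must survive the final deprotection.
- **The enabling feature.** C4 is a carbonyl carbon on C4a, with O1 on the neighbouring C8a, and C3 is the alpha carbon of C2, which is itself at the ketone oxidation level. C4 can therefore come from the formyl carbon of a salicylaldehyde whose phenol becomes O1, and C3 from the carbene carbon of an acyl carbene equivalent whose carbonyl becomes C2.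

## Retrosynthesis

**15 to 14.** The four O-benzyl bonds of 14 (three aryl ethers and the ring C ester) are cut last. A single neutral hydrogenolysis at room temperature is preferred to methyl ethers or an alkyl ester, whose removal would need Lewis acid or hydroxide and would risk decarboxylation of ring C or opening of ring B. The precursor 14 has no free acidic group and can be purified normally. The forward step must stop before the C2-C3 double bond is reduced.

**14 to 4 and 12.** Ring B is opened at C3-C4 and O1-C2. This gives salicylaldehyde 4 and sulfoxonium ylide 12, which combine through the 1,3-diketone 13. The neighbouring C2-C3 cut (a Claisen-type acylation) would need strong base next to the ring C ester. A C4-C4a cut (ring acylation) would leave the ring A regiochemistry open. The chosen cut uses neither base nor an electrophilic substitution on ring A, and it divides the target into two fragments of similar size, each with one aromatic ring already complete. The forward reaction must cleave the formyl C-H rather than an aryl C-H, and must close 13 through the phenol rather than onto the ring C ester.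

**4 to 3 to 1.** The benzyl ether at the future C7 and then the formyl C-C bond are cut, leading to 5-heptylresorcinol 1. Because 1 is symmetric, the two positions ortho to one hydroxyl and para to the other are identical, and formylation there places the aldehyde next to the heptyl chain. In 3 the hydroxyl para to the formyl group is the more acidic and is not hydrogen-bonded, so one benzyl group can be placed selectively. Two steps are needed.

**12 to 8 and 9.** The bond between the ketone carbon and the ylide carbon is cut, giving arylacetic acid 8 and trimethylsulfoxonium iodide 9. In the forward direction 8 is activated as acyl imidazolide 11 and acylates methylide 10. The acid is preferred to a diester precursor because only one acyl group is then activated. The hindered aryl benzyl ester must remain untouched.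

**8 to 6 to 5.** The CH2-CO2H bond of 8 is cut to the ortho-toluate 6, which is carboxylated through its benzylic lithium derivative 7. The three O-benzyl bonds of 6 are then cut to orsellinic acid 5, which already carries the complete ring C pattern. One perbenzylation installs both the phenol protection and the ester wanted at the end.

## Roads not taken

**Alternative 1:** The cut is C4-C4a, with O1-C2 already present as an aryl enol ether. In the forward key step the 3-aryloxybut-2-enoic acid A2 is activated to an acylium-type electrophile. Here ring A is bound through O1, and ring C is masked as a pivalate and a benzodioxinone. The electrophile attacks ring A ortho to the ether oxygen and gives protected siphulin A1.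

- *Merits.* No transition metal is needed, the ring closure of aryloxyacrylic acids is old and scalable, and the benzodioxinone masks the ring C acid and its ortho phenol in one group.
- *Weak points.* Ring A in A2 is no longer symmetric. The site between O1 and the heptyl chain is the wanted one but is crowded. The site between O1 and the benzyloxy group would give the 7-heptyl-5-benzyloxy isomer, and nothing in A2 enforces the choice. The electrophile must be generated in strong acid beside a benzyl ether, a ketal and a methylene that is benzylic and allylic to an enol ether. Only the Z isomer of A2 can close. Three kinds of protecting group mean three deprotections, and those of the pivalate and dioxinone need base or nucleophile, which endangers ring B.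
- *Comparison.* This road is cheaper in reagents and would compete if the acylation were regioselective. The chosen plan sets the ring A regiochemistry on symmetric 1 and carries only benzyl groups. Its price is a rhodium/silver catalyst and the preparation of ylide 12.

**Alternative 2:** The cut runs through ring C (C1'-C6' and C4'-C5'), which is made last. In the forward key step the 2-pyrone A4 already carries the complete chromone on its C6 methylene, a benzyl ester at C5 and a benzyloxy group at C4. It is heated with the ketene bis(silyl) acetal A5. Cycloaddition across the pyrone diene, followed by decarboxylative and desilylative aromatisation, gives A3, in which the C5' phenol is free and the C3' phenol is benzylated.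

- *Merits.* The ring C pattern is fixed by the pyrone, the conditions are thermal and neutral, and the two ring C phenols emerge differentiated. The chosen plan cannot offer that differentiation, which is of no use for 15 but useful for analogues.
- *Weak points.* A4 contains the whole chromone, so ring B must still be built by one of the other methods and ring C is merely postponed. A4 needs its own multistep synthesis. The electron-rich A5 can add in conjugate fashion to C2 of the chromone instead of cycloadding. The methylene between pyrone and chromone is strongly acidic.
- *Comparison.* Ring C with exactly this pattern can be bought as 5, so building it from a pyrone adds steps without solving the chromone problem. The chosen plan is shorter and only gives up the phenol differentiation.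

**Alternative 3:** The cut runs through ring A (C5-C6 and C4a-C8a). In the forward key step the 1,3-bis(silyloxy)diene A8 adds to ynone A7, whose alkyne terminus carries the heptyl chain and whose acyl group is a beta-methoxyenone bearing benzyl-protected ring C. After loss of the methoxy and silyl groups, ring A emerges aromatic as the 2-acylresorcinol A6. Acid would then close O1-C2 by addition-elimination at the beta-methoxyenone.

- *Merits.* The ring A regiochemistry follows from the polarisation of ynone and diene and is as secure as in the chosen plan. No selective monobenzylation is needed, and other chain lengths come simply from other alkynes. No precious metal is used. In flexibility this road is better than the chosen one.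
- *Weak points.* A7 is a base-sensitive bis-electrophile with an active methylene, and its preparation from 8 takes several steps. A8 can attack the beta-methoxyenone carbon (the future C2) instead of the ynone. A6 emerges with both phenols free, so the C7 hydroxyl is unprotected during ring B closure. The count of steps is clearly higher.
- *Comparison.* Regiocontrol is equal and flexibility is better. The chosen plan answers with brevity: ring A is bought with its heptyl chain as 1, and two steps turn it into 4.

Key step: step 6

## Route

Assumption: 5-heptylbenzene-1,3-diol and orsellinic acid (2,4-dihydroxy-6-methylbenzoic acid) are taken as purchased. The free acid is chosen over its methyl ester so that one perbenzylation gives the benzyl ester directly.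

Step 1
Reactants: 1 5-heptylbenzene-1,3-diol
Product: 3 2-heptyl-4,6-dihydroxybenzaldehyde, via aryl iminium chloride 2 (not isolated)
Conditions: POCl3, DMF, 0 °C to rt; then H2O, 50 °C
Reagents that add atoms: N,N-dimethylformamide, CN(C)C=O (formyl carbon; its Me2N unit also sits in 2); water, O (carbonyl oxygen of 3); phosphoryl chloride, O=P(Cl)(Cl)Cl (chloride counter-ion of 2 only)
Why: Vilsmeier-Haack formylation. The two positions ortho to one hydroxyl and para to the other are equivalent in symmetric 1 and are favoured over the position between the hydroxyls, so the formyl group enters next to the heptyl chain; hydrolysis of iminium salt 2 gives 3.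

Step 2
Reactants: 3 2-heptyl-4,6-dihydroxybenzaldehyde
Product: 4 4-(benzyloxy)-2-heptyl-6-hydroxybenzaldehyde
Conditions: BnBr (1.05 equiv), NaHCO3, KI (cat.), MeCN, 80 °C
Reagents that add atoms: benzyl bromide, BrCc1ccccc1
Why: Williamson ether synthesis. The hydroxyl ortho to the formyl group is held in a hydrogen bond and is poorly nucleophilic, while the para hydroxyl is the more acidic, so one equivalent of halide with a weak base should alkylate the para oxygen only, as is established for 2,4-dihydroxybenzaldehydes.

Step 3
Reactants: 5 2,4-dihydroxy-6-methylbenzoic acid (orsellinic acid)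
Product: 6 benzyl 2,4-bis(benzyloxy)-6-methylbenzoate
Conditions: BnBr (3.5 equiv), K2CO3, DMF, rt to 50 °C
Reagents that add atoms: benzyl bromide, BrCc1ccccc1
Why: Exhaustive Williamson O-alkylation. The carboxylate is benzylated first, which removes the tendency of the beta-resorcylic acid to decarboxylate, and the two phenoxides follow.

Step 4
Reactants: 6 benzyl 2,4-bis(benzyloxy)-6-methylbenzoate
Product: 8 2-[3,5-bis(benzyloxy)-2-(benzyloxycarbonyl)phenyl]acetic acid, via benzylic lithium species 7 (not isolated)
Conditions: LiN(iPr)2 (1.2 equiv), THF, -78 °C; CO2, -78 °C to rt; aq. HCl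
Reagents that add atoms: carbon dioxide, O=C=O; lithium diisopropylamide, [Li]N(C(C)C)C(C)C (lithium of 7 only)
Why: Lateral lithiation of an ortho-toluate followed by carboxylation. The aryl methyl protons are acidified by the ortho ester (dienolate-type anion 7), the doubly ortho-substituted ester resists self-condensation at -78 °C, and carbon dioxide traps the carbanion at carbon.

Step 5
Reactants: 8 2-[3,5-bis(benzyloxy)-2-(benzyloxycarbonyl)phenyl]acetic acid; 9 trimethylsulfoxonium iodide
Product: 12 benzyl 2,4-bis(benzyloxy)-6-[3-(dimethyl(oxo)-λ6-sulfanylidene)-2-oxopropyl]benzoate, via dimethylsulfoxonium methylide 10 (not isolated), via acyl imidazolide 11 (not isolated)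
Conditions: 8, 1,1'-carbonyldiimidazole, THF, rt; added to 9 (3 equiv) pre-treated with KOtBu (3 equiv) in THF (reflux, then 0 °C); 0 °C to rt
Reagents that add atoms: 1,1'-carbonyldiimidazole, O=C(n1ccnc1)n1ccnc1 (imidazolyl group of 11 only; no atoms in 12)
Why: Acylation of the Corey-Chaykovsky methylide by an activated carboxylic acid, the standard entry to beta-keto sulfoxonium ylides. Excess base deprotonates the first-formed acylsulfoxonium salt to the stabilised ylide 12, and the flanked, electron-rich aryl benzyl ester is far less electrophilic than acyl imidazolide 11.

Step 6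
Reactants: 4 4-(benzyloxy)-2-heptyl-6-hydroxybenzaldehyde; 12 benzyl 2,4-bis(benzyloxy)-6-[3-(dimethyl(oxo)-λ6-sulfanylidene)-2-oxopropyl]benzoate
Product: 14 benzyl 2,4-bis(benzyloxy)-6-{[7-(benzyloxy)-5-heptyl-4-oxo-4H-chromen-2-yl]methyl}benzoate (tetrabenzyl siphulin), via 1,3-diketone 13 (not isolated)
Conditions: [Cp*RhCl2]2 (2.5 mol%), AgSbF6 (10 mol%), PivOH (1 equiv), ClCH2CH2Cl, 80 °C
Reagents that add atoms: none
Why: AgSbF6 removes chloride to give a cationic Cp*Rh species (trivalent rhodium); the phenol of 4 binds it and the formyl C-H is cleaved by pivalate-assisted metalation to a five-membered acyl rhodacycle. Ylide 12 binds through carbon and loses dimethyl sulfoxide to give a rhodium carbene, migratory insertion of the acyl group forms C3-C4, and protonolysis releases diketone 13 and returns the catalyst. The phenol of 13 adds to the C2 ketone in a 6-exo-trig closure (O1-C2) and the hemiketal loses water in the acidic medium to give the aromatic pyranone of 14. The closest known reaction type is the rhodium-catalysed annulation of salicylaldehydes with sulfoxonium ylides to 2-substituted chromones. No stereocentre is formed. Formyl rather than aryl C-H cleavage is needed and is secured by the O,C-chelate that only the formyl group ortho to the phenol can form. Closure through the phenol rather than attack of the diketone on the ring C ester is also needed; it is secured by the absence of base, by the hindered doubly ortho-substituted benzyl ester and by the irreversible dehydration to the pyranone.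

Step 7
Reactants: 14 benzyl 2,4-bis(benzyloxy)-6-{[7-(benzyloxy)-5-heptyl-4-oxo-4H-chromen-2-yl]methyl}benzoate
Product: 15 siphulin, 2-[(5-heptyl-7-hydroxy-4-oxo-4H-chromen-2-yl)methyl]-4,6-dihydroxybenzoic acid
Conditions: H2 (1 atm), 10% Pd/C, EtOAc-MeOH, rt; stopped after uptake of four equivalents
Reagents that add atoms: none
Why: Catalytic hydrogenolysis of three benzyl ethers and one benzyl ester under neutral conditions at room temperature, which spares the decarboxylation-prone beta-resorcylic acid. The C2-C3 double bond is part of a vinylogous ester and is reduced much more slowly than O-benzyl bonds are cleaved.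

## Compound list

1 | 5-heptylbenzene-1,3-diol | CCCCCCCc1cc(O)cc(O)c1 | starting material
2 | [(2-heptyl-4,6-dihydroxyphenyl)methylidene]dimethylammonium chloride | CCCCCCCc1cc(O)cc(O)c1C=[N+](C)C.[Cl-] | intermediate
3 | 2-heptyl-4,6-dihydroxybenzaldehyde | CCCCCCCc1cc(O)cc(O)c1C=O | intermediate
4 | 4-(benzyloxy)-2-heptyl-6-hydroxybenzaldehyde | CCCCCCCc1cc(OCc2ccccc2)cc(O)c1C=O | intermediate
5 | 2,4-dihydroxy-6-methylbenzoic acid (orsellinic acid) | Cc1cc(O)cc(O)c1C(=O)O | starting material
6 | benzyl 2,4-bis(benzyloxy)-6-methylbenzoate | Cc1cc(OCc2ccccc2)cc(OCc2ccccc2)c1C(=O)OCc1ccccc1 | intermediate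
7 | benzyl 2,4-bis(benzyloxy)-6-(lithiomethyl)benzoate | [Li]Cc1cc(OCc2ccccc2)cc(OCc2ccccc2)c1C(=O)OCc1ccccc1 | intermediate
8 | 2-[3,5-bis(benzyloxy)-2-(benzyloxycarbonyl)phenyl]acetic acid | OC(=O)Cc1cc(OCc2ccccc2)cc(OCc2ccccc2)c1C(=O)OCc1ccccc1 | intermediate
9 | trimethylsulfoxonium iodide | C[S+](C)(C)=O.[I-] | starting material
10 | dimethylsulfoxonium methylide | C[S+](C)(=O)[CH2-] | intermediate
11 | benzyl 2,4-bis(benzyloxy)-6-[2-(1H-imidazol-1-yl)-2-oxoethyl]benzoate | O=C(Cc1cc(OCc2ccccc2)cc(OCc2ccccc2)c1C(=O)OCc1ccccc1)n1ccnc1 | intermediate
12 | benzyl 2,4-bis(benzyloxy)-6-[3-(dimethyl(oxo)-λ6-sulfanylidene)-2-oxopropyl]benzoate | CS(C)(=O)=CC(=O)Cc1cc(OCc2ccccc2)cc(OCc2ccccc2)c1C(=O)OCc1ccccc1 | intermediate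
13 | benzyl 2,4-bis(benzyloxy)-6-{4-[4-(benzyloxy)-2-heptyl-6-hydroxyphenyl]-2,4-dioxobutyl}benzoate | CCCCCCCc1cc(OCc2ccccc2)cc(O)c1C(=O)CC(=O)Cc1cc(OCc2ccccc2)cc(OCc2ccccc2)c1C(=O)OCc1ccccc1 | intermediate
14 | benzyl 2,4-bis(benzyloxy)-6-{[7-(benzyloxy)-5-heptyl-4-oxo-4H-chromen-2-yl]methyl}benzoate (tetrabenzyl siphulin) | CCCCCCCc1cc(OCc3ccccc3)cc2oc(Cc3cc(OCc4ccccc4)cc(OCc4ccccc4)c3C(=O)OCc3ccccc3)cc(=O)c12 | intermediate
15 | siphulin, 2-[(5-heptyl-7-hydroxy-4-oxo-4H-chromen-2-yl)methyl]-4,6-dihydroxybenzoic acid | CCCCCCCc1cc(O)cc2oc(Cc3cc(O)cc(O)c3C(=O)O)cc(=O)c12 | target

## Step count and least certain steps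

Total step count: 7. Longest linear sequence: 5 steps (5 to 6 to 8 to 12 to 14 to 15; steps 3 to 7). The aldehyde branch (steps 1 and 2) joins at step 6.

**Step 6 (key step).** The most likely failure is slow migratory insertion at an acyl-rhodium centre that is flanked by the heptyl chain. Ylide 12 would then be consumed by protonation or self-coupling, or the acyl-rhodium species would decarbonylate, before C3-C4 forms. A second risk is attack of the enolised diketone on the ring C ester in place of pyranone closure.

The fallback forms C2-C3 by a Claisen-type acylation. It sets out from 1 and from 8 (through its imidazolide 11) and returns to the route at 14 through 13. Friedel-Crafts acetylation of 1 (AcOH, BF3·OEt2, 90 °C) should give 1-(2-heptyl-4,6-dihydroxyphenyl)ethan-1-one F1. Selective benzylation as in step 2 should give 1-[4-(benzyloxy)-2-heptyl-6-hydroxyphenyl]ethan-1-one F2. The dianion of F2 (LiN(SiMe3)2, 3 equiv, THF, -78 °C) would be acylated by 11 to give 13 after a cold acidic quench. TsOH in toluene at 80 °C would then close 13 to 14. This costs one more step and exposes the ring C ester to base, which is why it is held in reserve.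

**Step 5.** The basic methylide 10 may deprotonate the arylacetyl methylene of 11, leading to ketene formation and oligomerisation. The carbanionic carbon of 12 may also undergo a Claisen-type closure onto the neighbouring benzyl ester under the basic conditions.

The fallback replaces the ylide by a diazoketone as carbene source. It sets out from 8 and returns at 14. Acid 8 would be converted (isobutyl chloroformate, Et3N, THF, -15 °C) into the mixed anhydride benzyl 2,4-bis(benzyloxy)-6-{2-[(isobutoxycarbonyl)oxy]-2-oxoethyl}benzoate F3. Trimethylsilyldiazomethane in THF-MeCN would turn it into benzyl 2,4-bis(benzyloxy)-6-(3-diazo-2-oxopropyl)benzoate F4. Slow addition of F4 to 4 under the catalyst system of step 6 should give the same rhodium carbene with loss of dinitrogen, and hence 13 and 14. No strong base touches the ring C ester on this path.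

**Step 4.** Deprotonation may occur at the O-CH2 of the benzyl ester (followed by acyl migration) or at a benzyl ether methylene instead of the aryl methyl group. The lithiated species may also add to the ester of unreacted 6.

The fallback lithiates the carboxylate dianion instead of the ester. It sets out from 6 and returns at 8. Saponification (KOH, DMSO-H2O, 80 °C) should give 2,4-bis(benzyloxy)-6-methylbenzoic acid F5. Its dianion (s-BuLi, 2.2 equiv, THF, -78 °C), quenched with carbon dioxide, should give 2-(carboxymethyl)-4,6-bis(benzyloxy)benzoic acid F6. Benzylation of both carboxyl groups (BnBr, K2CO3, DMF) would give benzyl 2,4-bis(benzyloxy)-6-[2-(benzyloxy)-2-oxoethyl]benzoate F7. Hydrolysis with one equivalent of LiOH in THF-H2O at 0 °C should cleave only the unhindered arylacetic ester and give 8.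

**Step 7.** Over-reduction of the C2-C3 double bond to the chromanone is the main risk. It becomes more likely if cleavage of the hindered benzyl ester is slow and the exposure to hydrogen must be prolonged.

The fallback removes the benzyl groups by Lewis acid instead of hydrogen. It sets out from 14 and arrives directly at 15. BCl3 with pentamethylbenzene as cation scavenger in CH2Cl2, -78 °C to 0 °C, should cleave the three ethers and the ester without touching the pyranone. The low temperature guards against decarboxylation. No new intermediate is isolated.

## Further compounds

F1 | step 6 | 1-(2-heptyl-4,6-dihydroxyphenyl)ethan-1-one | CCCCCCCc1cc(O)cc(O)c1C(C)=O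
F2 | step 6 | 1-[4-(benzyloxy)-2-heptyl-6-hydroxyphenyl]ethan-1-one | CCCCCCCc1cc(OCc2ccccc2)cc(O)c1C(C)=O
F3 | step 5 | benzyl 2,4-bis(benzyloxy)-6-{2-[(isobutoxycarbonyl)oxy]-2-oxoethyl}benzoate | CC(C)COC(=O)OC(=O)Cc1cc(OCc2ccccc2)cc(OCc2ccccc2)c1C(=O)OCc1ccccc1
F4 | step 5 | benzyl 2,4-bis(benzyloxy)-6-(3-diazo-2-oxopropyl)benzoate | [N-]=[N+]=CC(=O)Cc1cc(OCc2ccccc2)cc(OCc2ccccc2)c1C(=O)OCc1ccccc1
F5 | step 4 | 2,4-bis(benzyloxy)-6-methylbenzoic acid | Cc1cc(OCc2ccccc2)cc(OCc2ccccc2)c1C(=O)O
F6 | step 4 | 2-(carboxymethyl)-4,6-bis(benzyloxy)benzoic acid | OC(=O)Cc1cc(OCc2ccccc2)cc(OCc2ccccc2)c1C(=O)O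
F7 | step 4 | benzyl 2,4-bis(benzyloxy)-6-[2-(benzyloxy)-2-oxoethyl]benzoate | O=C(Cc1cc(OCc2ccccc2)cc(OCc2ccccc2)c1C(=O)OCc1ccccc1)OCc1ccccc1
F0 | step 7 | none | none
A1 | alternative 1 | protected siphulin with C7 benzyl ether, C5' pivalate and ring C benzodioxinone | CCCCCCCc1cc(OCc3ccccc3)cc2oc(Cc3cc(OC(=O)C(C)(C)C)cc4OC(C)(C)OC(=O)c34)cc(=O)c12
A2 | alternative 1 | (Z)-3-[3-(benzyloxy)-5-heptylphenoxy]-4-[2,2-dimethyl-4-oxo-7-(pivaloyloxy)-4H-benzo[d][1,3]dioxin-5-yl]but-2-enoic acid | CCCCCCCc1cc(OCc2ccccc2)cc(O/C(Cc2cc(OC(=O)C(C)(C)C)cc3OC(C)(C)OC(=O)c23)=C\C(=O)O)c1
A3 | alternative 2 | benzyl 2-(benzyloxy)-6-{[7-(benzyloxy)-5-heptyl-4-oxo-4H-chromen-2-yl]methyl}-4-hydroxybenzoate (tribenzyl siphulin, C5' phenol free) | CCCCCCCc1cc(OCc3ccccc3)cc2oc(Cc3cc(O)cc(OCc4ccccc4)c3C(=O)OCc3ccccc3)cc(=O)c12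
A4 | alternative 2 | benzyl 4-(benzyloxy)-6-{[7-(benzyloxy)-5-heptyl-4-oxo-4H-chromen-2-yl]methyl}-2-oxo-2H-pyran-5-carboxylate | CCCCCCCc1cc(OCc3ccccc3)cc2oc(Cc3oc(=O)cc(OCc4ccccc4)c3C(=O)OCc3ccccc3)cc(=O)c12
A5 | alternative 2 | 1,1-bis(trimethylsilyloxy)ethene | C=C(O[Si](C)(C)C)O[Si](C)(C)C
A6 | alternative 3 | benzyl 2,4-bis(benzyloxy)-6-[(E)-4-(2-heptyl-4,6-dihydroxyphenyl)-2-methoxy-4-oxobut-2-en-1-yl]benzoate | CCCCCCCc1cc(O)cc(O)c1C(=O)/C=C(/OC)Cc1cc(OCc2ccccc2)cc(OCc2ccccc2)c1C(=O)OCc1ccccc1
A7 | alternative 3 | benzyl 2,4-bis(benzyloxy)-6-[(E)-2-methoxy-4-oxotridec-2-en-5-yn-1-yl]benzoate | CCCCCCCC#CC(=O)/C=C(/OC)Cc1cc(OCc2ccccc2)cc(OCc2ccccc2)c1C(=O)OCc1ccccc1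
A8 | alternative 3 | 1-methoxy-1,3-bis(trimethylsilyloxy)buta-1,3-diene | C=C(O[Si](C)(C)C)C=C(OC)O[Si](C)(C)C
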